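Everything rests on cutting the C6–C1 bond of ring A. Spiro carbon C6 lies para to the oxygen-bearing C9 of ring B and carries C1 with its exocyclic methylene, so ring B can be carried as a flat para-alkylphenol. In one isomerisation, a monovalent gold catalyst makes the phenol attack a pendant terminal alkyne through its ipso carbon: ring A closes, the quaternary spiro centre and the methylene appear, and ring B becomes a symmetric cyclohexadienone. The precursor is a 4-substituted phenol whose benzylic gem-dimethyl carbon (C5) is followed by the C4 bromide, the silyl-protected C3 carbinol and a propargyl end, both stereocentres already in place.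

Key step: step 6

Remarks on the chemistry
- Locants: names use the spiro[5.5]undecane numbering of the core: ring A = C1–C6 (C1 bears the methylene), ring B = C6–C11 (C10 is the ketone carbon of the target). The cis C3–O/C4–Br pair of ring A is the 1,2-anti bromohydrin of the open chain.
- Precursor design: the phenol is carried as its aryl silyl ether and freed only under non-basic conditions, because as a phenoxide the 4-hydroxyphenyl group, which is β to the C4 bromide, would expel bromide through its para carbon. For the same reason the gold catalyst is preformed and silver-free.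
- Assumption: the (2S,5S) amine of step 2 is assigned from steric models. If a first run shows the opposite sense, the mirror-image catalyst is used and nothing else changes. The rhodium complex of step 7 is used as whichever enantiomer a first run shows to deliver the drawn configuration.
- Assumption: 1, 2, 7 and 18 are bought.

Step 1
Reactants: 1 (4-bromophenoxy)(tert-butyl)dimethylsilane; 2 3-methylbut-2-enal
Product: 5 3-[4-(tert-butyldimethylsilyloxy)phenyl]-3-methylbutanal, via arylmagnesium bromide 3 (not isolated), via trimethylsilyl enol ether 4 (not isolated)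
Conditions: Mg, THF, 40 °C; then CuBr·SMe2 (10 mol%), TMSCl, DMPU, 2, THF, −78 °C; then 1 M HCl, 0 °C
Reagents that add atoms: none
Why: Copper-catalysed, chlorotrimethylsilane-accelerated 1,4-addition of the aryl Grignard reagent to the β,β-disubstituted enal builds the benzylic quaternary carbon C5 in one operation, the silyl enol ether is hydrolysed on work-up, and no stereocentre is formed.

Step 2
Reactants: 5 3-[4-(tert-butyldimethylsilyloxy)phenyl]-3-methylbutanal
Product: 6 (2R)-2-bromo-3-[4-(tert-butyldimethylsilyloxy)phenyl]-3-methylbutanal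
Conditions: (2S,5S)-2,5-diphenylpyrrolidine (20 mol%), 4,4-dibromo-2,6-di-tert-butylcyclohexa-2,5-dien-1-one, PhCO2H (20 mol%), H2O, CH2Cl2–pentane, −24 °C; used crude
Reagents that add atoms: 4,4-dibromo-2,6-di-tert-butylcyclohexa-2,5-dien-1-one, CC(C)(C)C1=CC(Br)(Br)C=C(C(C)(C)C)C1=O
Why: Enamine-mediated organocatalytic α-bromination, in which the C2-symmetric pyrrolidine forms the E-enamine of this unbranched aldehyde and shields one face so that bromine enters from the other and sets C4 as R, the neopentyl-type α-bromo aldehyde being slow to enolise and therefore carried on crude.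

Step 3
Reactants: 6 (2R)-2-bromo-3-[4-(tert-butyldimethylsilyloxy)phenyl]-3-methylbutanal; 7 propargyl bromide
Product: 9 (4S,5R)-5-bromo-6-[4-(tert-butyldimethylsilyloxy)phenyl]-6-methylhept-1-yn-4-ol, via allenylzinc bromide 8 (not isolated)
Conditions: 7, zinc dust, THF, 0 °C; decanted onto 6, THF, −78 °C; sat. aq. NH4Cl, −78 °C
Reagents that add atoms: none
Why: Barbier-type propargylation in which the preformed allenylzinc reagent adds through a cyclic SE2' transition state to give the homopropargylic alcohol, the Cornforth arrangement (C–Br opposed to the carbonyl dipole, attack past hydrogen and away from the tertiary group) setting C3 as S, that is the 1,2-anti bromohydrin, while the cold quench keeps the zinc alkoxide from closing to the epoxide.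

Step 4
Reactants: 9 (4S,5R)-5-bromo-6-[4-(tert-butyldimethylsilyloxy)phenyl]-6-methylhept-1-yn-4-ol
Product: 10 tert-butyl{4-[(3R,4S)-3-bromo-4-(tert-butyldimethylsilyloxy)-2-methylhept-6-yn-2-yl]phenoxy}dimethylsilane
Conditions: TBSOTf, 2,6-lutidine, CH2Cl2, −78 to 0 °C
Reagents that add atoms: tert-butyldimethylsilyl triflate (TBSOTf), CC(C)(C)[Si](C)(C)OS(=O)(=O)C(F)(F)F
Why: Silyl triflate etherification of the hindered secondary alcohol under a weak non-nucleophilic base, which blocks epoxide formation from the anti bromohydrin and oxygen attack on the alkyne in step 6 and touches no stereocentre.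

Step 5
Reactants: 10 tert-butyl{4-[(3R,4S)-3-bromo-4-(tert-butyldimethylsilyloxy)-2-methylhept-6-yn-2-yl]phenoxy}dimethylsilane
Product: 11 4-[(3R,4S)-3-bromo-4-(tert-butyldimethylsilyloxy)-2-methylhept-6-yn-2-yl]phenol
Conditions: KHF2, MeOH, rt
Reagents that add atoms: none
Why: Selective desilylation, since bifluoride in methanol cleaves the aryl silyl ether far faster than the hindered secondary alkyl silyl ether and releases the phenol in its neutral form, so that no phenoxide is present to displace the β-bromide at C4.

Step 6
Reactants: 11 4-[(3R,4S)-3-bromo-4-(tert-butyldimethylsilyloxy)-2-methylhept-6-yn-2-yl]phenol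
Product: 12 (3S,4R)-4-bromo-3-(tert-butyldimethylsilyloxy)-5,5-dimethyl-1-methylidenespiro[5.5]undeca-7,10-dien-9-one
Conditions: (Ph3P)AuNTf2 (5 mol%), CH2Cl2, 4 Å MS, 0 °C to rt
Reagents that add atoms: none
Why: Proposed new method: the cationic gold centre binds the terminal alkyne and makes its internal carbon electrophilic, the phenol attacks it anti through the carbon para to oxygen (its ipso carbon, the vinylogous enol position) to give a vinylgold oxocarbenium ion, loss of the O–H proton gives the cross-conjugated dienone and that proton cleaves the C–Au bond to leave the 1,1-disubstituted alkene, so the step is a pure isomerisation. The closest known reactions are gold- or silver-catalysed dearomatising ipso-cyclisations of phenol-tethered ynones, electrophilic ipso-halocyclisations of para-oxygenated aryl alkynes and the Conia-ene reaction, whereas an unactivated terminal alkyne closing a six-membered ring in this way has not been shown. Ring A closes in the 6-exo-dig mode with Markovnikov regiochemistry. No stereocentre is created, because the two dienone arms are identical and C6 is therefore not yet stereogenic, and C3 and C4 are untouched. The step needs only site selectivity (ipso attack over ortho attack, over attack by the silyl ether oxygen and over hydration), and the quaternary C5 holds the alkyne over the ipso carbon through the gem-dimethyl effect while ortho attack would need a seven-membered ring. The preformed silver-free catalyst and the dry non-basic medium ensure that the C4 bromide, which is β to the arene, is neither abstracted nor displaced.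

Step 7
Reactants: 12 (3S,4R)-4-bromo-3-(tert-butyldimethylsilyloxy)-5,5-dimethyl-1-methylidenespiro[5.5]undeca-7,10-dien-9-one
Product: 14 (3S,4R,6R)-4-bromo-3-(tert-butyldimethylsilyloxy)-5,5-dimethyl-1-methylidenespiro[5.5]undec-10-en-9-one, via silyl dienol ether 13 (not isolated)
Conditions: [2,6-bis(4-isopropyl-4,5-dihydrooxazol-2-yl)phenyl]Rh(OAc)2(OH2) (2 mol%; the enantiomer that gives the 6R enone), (EtO)2MeSiH, toluene, 50 °C; then 1 M HCl, THF, 0 °C
Reagents that add atoms: none
Why: Rhodium-hydride conjugate hydrosilylation of a 4,4-disubstituted cyclohexadienone, a known catalyst-controlled differentiation of the two enone arms, in which the C2-symmetric pincer ligand reads the difference between the C1 methylene flank and the C5 gem-dimethyl flank of the spiro carbon and delivers hydride to C7 only, making C6 stereogenic (R), while the primary product is a silyloxydiene and no longer an enone so that reduction stops after one arm and hydrolysis gives the conjugated enone.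

Step 8
Reactants: 14 (3S,4R,6R)-4-bromo-3-(tert-butyldimethylsilyloxy)-5,5-dimethyl-1-methylidenespiro[5.5]undec-10-en-9-one
Product: 17 (3S,4R,6R,10R)-4-bromo-3-(tert-butyldimethylsilyloxy)-10-hydroxy-5,5-dimethyl-1-methylidenespiro[5.5]undecan-9-one, via silyl enol ether 15 (not isolated), via silyloxy epoxide 16 (not isolated)
Conditions: [(Ph3P)CuH]6 (3 mol%), PhMe2SiH, toluene, rt; then DMDO, acetone–CH2Cl2, −78 °C; then AcOH, THF–H2O, 0 °C
Reagents that add atoms: dimethyldioxirane (DMDO), CC1(C)OO1
Why: Copper-hydride 1,4-hydrosilylation fixes the silyl enol ether at C9=C10, and Rubottom oxidation with dimethyldioxirane, which attacks this electron-rich alkene much faster than the 1,1-disubstituted C1 methylene and from the face opposite the pseudo-axial C1, should give after mild acid the equatorial C10 carbinol (R, cis to C5), a centre that is oxidised away in step 10.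

Step 9
Reactants: 17 (3S,4R,6R,10R)-4-bromo-3-(tert-butyldimethylsilyloxy)-10-hydroxy-5,5-dimethyl-1-methylidenespiro[5.5]undecan-9-one; 18 chloroiodomethane
Product: 20 (3S,4R,6R,9S,10R)-4-bromo-3-(tert-butyldimethylsilyloxy)-9-(chloromethyl)-5,5-dimethyl-1-methylidenespiro[5.5]undecane-9,10-diol, via chloromethyllithium 19 (not isolated)
Conditions: 18, MeLi·LiBr (slow addition), THF–Et2O, −78 °C; AcOH, −78 °C
Reagents that add atoms: none
Why: Carbenoid addition in Barbier mode, in which chloromethyllithium formed by iodine–lithium exchange adds irreversibly to the C9 ketone while the lithium alkoxide at C10 chelates the carbonyl (Cram chelate), so that the carbenoid enters from the equatorial direction past the axial C10 hydrogen and the new hydroxyl is axial and cis to C5 (C9 = S), the cold acidic quench keeping the chlorohydrin from closing to the epoxide.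

Step 10
Reactants: 20 (3S,4R,6R,9S,10R)-4-bromo-3-(tert-butyldimethylsilyloxy)-9-(chloromethyl)-5,5-dimethyl-1-methylidenespiro[5.5]undecane-9,10-diol
Product: 21 (3S,4R,6R,9S)-4-bromo-3-(tert-butyldimethylsilyloxy)-9-(chloromethyl)-9-hydroxy-5,5-dimethyl-1-methylidenespiro[5.5]undecan-10-one
Conditions: IBX, DMSO, rt
Reagents that add atoms: none
Why: IBX oxidation converts the secondary C10 alcohol into the ketone without cleaving the 1,2-diol and without base, so the tertiary chlorohydrin at C9 keeps its constitution and configuration.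

Step 11
Reactants: 21 (3S,4R,6R,9S)-4-bromo-3-(tert-butyldimethylsilyloxy)-9-(chloromethyl)-9-hydroxy-5,5-dimethyl-1-methylidenespiro[5.5]undecan-10-one
Product: 22 (3S,4R,6R,9S)-4-bromo-9-(chloromethyl)-3,9-dihydroxy-5,5-dimethyl-1-methylidenespiro[5.5]undecan-10-one
Conditions: HF·pyridine, pyridine, THF, 0 °C to rt
Reagents that add atoms: none
Why: Acidic fluoride desilylation removes the hindered secondary silyl ether without base, which would close the chlorohydrin to an epoxide or isomerise the α-ketol, and it affects no stereocentre because the cis bromohydrin of ring A cannot form an epoxide.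

Compound list
1 | (4-bromophenoxy)(tert-butyl)dimethylsilane | CC(C)(C)[Si](C)(C)Oc1ccc(Br)cc1 | starting material
2 | 3-methylbut-2-enal | CC(C)=CC=O | starting material
3 | [4-(tert-butyldimethylsilyloxy)phenyl]magnesium bromide | CC(C)(C)[Si](C)(C)Oc1ccc([Mg]Br)cc1 | intermediate
4 | trimethylsilyl enol ether of 5 (E/Z mixture), tert-butyldimethyl{4-[2-methyl-4-(trimethylsilyloxy)but-3-en-2-yl]phenoxy}silane | C[Si](C)(C)OC=CC(C)(C)c1ccc(O[Si](C)(C)C(C)(C)C)cc1 | intermediate
5 | 3-[4-(tert-butyldimethylsilyloxy)phenyl]-3-methylbutanal | O=CCC(C)(C)c1ccc(O[Si](C)(C)C(C)(C)C)cc1 | intermediate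
6 | (2R)-2-bromo-3-[4-(tert-butyldimethylsilyloxy)phenyl]-3-methylbutanal | O=C[C@H](Br)C(C)(C)c1ccc(O[Si](C)(C)C(C)(C)C)cc1 | intermediate
7 | propargyl bromide (3-bromoprop-1-yne) | C#CCBr | starting material
8 | allenylzinc bromide (propa-1,2-dienylzinc bromide) | C=C=C[Zn]Br | intermediate
9 | (4S,5R)-5-bromo-6-[4-(tert-butyldimethylsilyloxy)phenyl]-6-methylhept-1-yn-4-ol | C#CC[C@H](O)[C@H](Br)C(C)(C)c1ccc(O[Si](C)(C)C(C)(C)C)cc1 | intermediate
10 | tert-butyl{4-[(3R,4S)-3-bromo-4-(tert-butyldimethylsilyloxy)-2-methylhept-6-yn-2-yl]phenoxy}dimethylsilane | C#CC[C@H](O[Si](C)(C)C(C)(C)C)[C@H](Br)C(C)(C)c1ccc(O[Si](C)(C)C(C)(C)C)cc1 | intermediate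
11 | 4-[(3R,4S)-3-bromo-4-(tert-butyldimethylsilyloxy)-2-methylhept-6-yn-2-yl]phenol (cyclisation precursor) | C#CC[C@H](O[Si](C)(C)C(C)(C)C)[C@H](Br)C(C)(C)c1ccc(O)cc1 | intermediate
12 | (3S,4R)-4-bromo-3-(tert-butyldimethylsilyloxy)-5,5-dimethyl-1-methylidenespiro[5.5]undeca-7,10-dien-9-one | C=C1C[C@H](O[Si](C)(C)C(C)(C)C)[C@H](Br)C(C)(C)C12C=CC(=O)C=C2 | intermediate
13 | (3S,4R,6R)-4-bromo-3-(tert-butyldimethylsilyloxy)-9-[diethoxy(methyl)silyloxy]-5,5-dimethyl-1-methylidenespiro[5.5]undeca-8,10-diene | C=C1C[C@H](O[Si](C)(C)C(C)(C)C)[C@H](Br)C(C)(C)[C@@]12CC=C(O[Si](C)(OCC)OCC)C=C2 | intermediate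
14 | (3S,4R,6R)-4-bromo-3-(tert-butyldimethylsilyloxy)-5,5-dimethyl-1-methylidenespiro[5.5]undec-10-en-9-one | C=C1C[C@H](O[Si](C)(C)C(C)(C)C)[C@H](Br)C(C)(C)[C@@]12CCC(=O)C=C2 | intermediate
15 | (3S,4R,6R)-4-bromo-3-(tert-butyldimethylsilyloxy)-9-[dimethyl(phenyl)silyloxy]-5,5-dimethyl-1-methylidenespiro[5.5]undec-9-ene | C=C1C[C@H](O[Si](C)(C)C(C)(C)C)[C@H](Br)C(C)(C)[C@@]12CCC(O[Si](C)(C)c3ccccc3)=CC2 | intermediate
16 | (3S,4R,6R,9R,10R)-4-bromo-3-(tert-butyldimethylsilyloxy)-9-[dimethyl(phenyl)silyloxy]-9,10-epoxy-5,5-dimethyl-1-methylidenespiro[5.5]undecane (epoxide oxygen cis to C5) | C=C1C[C@H](O[Si](C)(C)C(C)(C)C)[C@H](Br)C(C)(C)[C@@]12CC[C@]3(O[Si](C)(C)c4ccccc4)O[C@@H]3C2 | intermediate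
17 | (3S,4R,6R,10R)-4-bromo-3-(tert-butyldimethylsilyloxy)-10-hydroxy-5,5-dimethyl-1-methylidenespiro[5.5]undecan-9-one | C=C1C[C@H](O[Si](C)(C)C(C)(C)C)[C@H](Br)C(C)(C)[C@@]12CCC(=O)[C@H](O)C2 | intermediate
18 | chloroiodomethane | ClCI | starting material
19 | chloromethyllithium | [Li]CCl | intermediate
20 | (3S,4R,6R,9S,10R)-4-bromo-3-(tert-butyldimethylsilyloxy)-9-(chloromethyl)-5,5-dimethyl-1-methylidenespiro[5.5]undecane-9,10-diol | C=C1C[C@H](O[Si](C)(C)C(C)(C)C)[C@H](Br)C(C)(C)[C@@]12CC[C@@](O)(CCl)[C@H](O)C2 | intermediate
21 | (3S,4R,6R,9S)-4-bromo-3-(tert-butyldimethylsilyloxy)-9-(chloromethyl)-9-hydroxy-5,5-dimethyl-1-methylidenespiro[5.5]undecan-10-one | C=C1C[C@H](O[Si](C)(C)C(C)(C)C)[C@H](Br)C(C)(C)[C@@]12CC[C@@](O)(CCl)C(=O)C2 | intermediate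
22 | (3S,4R,6R,9S)-4-bromo-9-(chloromethyl)-3,9-dihydroxy-5,5-dimethyl-1-methylidenespiro[5.5]undecan-10-one (CNP0273087.1) | C=C1C[C@H](O)[C@H](Br)C(C)(C)[C@@]12CC[C@@](O)(CCl)C(=O)C2 | target

Total step count: 11. Longest linear sequence: 11 steps (the route is linear from 1).

Steps most likely to fail

Step 6 (proposed new method). The arene may fail to engage the gold-bound alkyne, so that hydration or oligomerisation of the alkyne takes over, or the spiro-dienone may suffer an acid-promoted 1,2-shift back to a phenol. The fallback uses known chemistry and sets out from 10, leaving out step 5. Iodine monochloride in CH2Cl2 at −78 °C turns the alkyne into an iodonium ion that the silyloxy-arene captures through its ipso carbon in the same 6-exo sense, an electrophilic ipso-iodocyclisation of a para-oxygenated aryl alkyne. Loss of the aryl silyl group as its chloride gives (3S,4R)-4-bromo-3-(tert-butyldimethylsilyloxy)-1-[(E)-iodomethylidene]-5,5-dimethylspiro[5.5]undeca-7,10-dien-9-one F1. Palladium-catalysed transfer hydrogenolysis of the vinylic C–I bond (Pd(PPh3)4, HCO2H, Et3N, DMF, 50 °C), to which the secondary alkyl bromide is inert, brings the material back to the route at 12.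

Step 7. Discrimination between the two enone arms may be insufficient, giving the C6 epimer alongside 14, or hydride transfer next to the quaternary carbon may be slow enough for the exocyclic alkene to isomerise. Direction by the C3 oxygen itself was not relied on: in the spiro frame that oxygen lies in the plane of ring B and points at the C11–H bond, not at the enone π face, and the ether it would form is a strained 2-oxabicyclo[2.2.2]octane. The fallback sets out from 12. Exhaustive conjugate reduction with excess [(Ph3P)CuH]6 in wet THF gives the symmetric (3S,4R)-4-bromo-3-(tert-butyldimethylsilyloxy)-5,5-dimethyl-1-methylidenespiro[5.5]undecan-9-one F2. Group-selective deprotonation with lithium (S,S)-bis(1-phenylethyl)amide and internal TMSCl quench in THF at −100 °C then gives (3S,4R,6R)-4-bromo-3-(tert-butyldimethylsilyloxy)-5,5-dimethyl-1-methylidene-9-(trimethylsilyloxy)spiro[5.5]undec-9-ene F3, the antipode of the base being chosen by analogy with 4-substituted cyclohexanones. Oxidation of F3 with DMDO and aqueous AcOH as in step 8 comes back to the route at 17.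

Step 9. Facial control at C9 may be lost through axial entry of the carbenoid, or the chloro-alkoxide may close to the epoxide or the ketol may enolise before addition. The fallback sets out from 17. Silylation (TESCl, imidazole, CH2Cl2) gives (3S,4R,6R,10R)-4-bromo-3-(tert-butyldimethylsilyloxy)-5,5-dimethyl-1-methylidene-10-(triethylsilyloxy)spiro[5.5]undecan-9-one F4. Corey–Chaykovsky epoxidation with dimethylsulfoxonium methylide (Me3S(O)I, NaH, DMSO), whose reversible betaine formation places the CH2 group equatorial and the oxygen axial, gives the C9 spiro-oxirane of F4 (oxirane oxygen cis to C5, oxirane CH2 cis to C1) F5. Chloride opening at the primary carbon (LiCl, AcOH, THF) gives (3S,4R,6R,9S,10R)-4-bromo-3-(tert-butyldimethylsilyloxy)-9-(chloromethyl)-5,5-dimethyl-1-methylidene-10-(triethylsilyloxy)spiro[5.5]undecan-9-ol F6. Selective removal of the triethylsilyl group (PPTS, MeOH, 0 °C) comes back to the route at 20.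

Further compounds
F1 | step 6 | (3S,4R)-4-bromo-3-(tert-butyldimethylsilyloxy)-1-[(E)-iodomethylidene]-5,5-dimethylspiro[5.5]undeca-7,10-dien-9-one | I/C=C1\C[C@H](O[Si](C)(C)C(C)(C)C)[C@H](Br)C(C)(C)C12C=CC(=O)C=C2
F2 | step 7 | (3S,4R)-4-bromo-3-(tert-butyldimethylsilyloxy)-5,5-dimethyl-1-methylidenespiro[5.5]undecan-9-one | C=C1C[C@H](O[Si](C)(C)C(C)(C)C)[C@H](Br)C(C)(C)C12CCC(=O)CC2
F3 | step 7 | (3S,4R,6R)-4-bromo-3-(tert-butyldimethylsilyloxy)-5,5-dimethyl-1-methylidene-9-(trimethylsilyloxy)spiro[5.5]undec-9-ene | C=C1C[C@H](O[Si](C)(C)C(C)(C)C)[C@H](Br)C(C)(C)[C@@]12CCC(O[Si](C)(C)C)=CC2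
F4 | step 9 | (3S,4R,6R,10R)-4-bromo-3-(tert-butyldimethylsilyloxy)-5,5-dimethyl-1-methylidene-10-(triethylsilyloxy)spiro[5.5]undecan-9-one | C=C1C[C@H](O[Si](C)(C)C(C)(C)C)[C@H](Br)C(C)(C)[C@@]12CCC(=O)[C@H](O[Si](CC)(CC)CC)C2
F5 | step 9 | C9 spiro-oxirane of F4 (9R; oxirane oxygen cis to C5, oxirane CH2 cis to C1) | C=C1C[C@H](O[Si](C)(C)C(C)(C)C)[C@H](Br)C(C)(C)[C@@]12CC[C@@]3(CO3)[C@H](O[Si](CC)(CC)CC)C2
F6 | step 9 | (3S,4R,6R,9S,10R)-4-bromo-3-(tert-butyldimethylsilyloxy)-9-(chloromethyl)-5,5-dimethyl-1-methylidene-10-(triethylsilyloxy)spiro[5.5]undecan-9-ol | C=C1C[C@H](O[Si](C)(C)C(C)(C)C)[C@H](Br)C(C)(C)[C@@]12CC[C@@](O)(CCl)[C@H](O[Si](CC)(CC)CC)C2
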